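The pyrone ring is disconnected at C3–C4 and O1–C2. In the target, the arene hydroxyl flanked by the methylene bridge and the acyl group is joined through the bridge carbon and pyrone C3 to the pyrone carbonyl C2, so this O–aryl–CH2–C3–C2 array is pre-assembled as the lactone ring of a 3,4-dihydrocoumarin. In one operation the lactone enolate is C-acylated by methylketene dimer, which supplies C4, C5 (methyl), C6 (ethyl) and the future O1; the liberated C6 oxygen then displaces the arene oxide from C2, so the lactone ring opens as the pyrone ring closes. The precursor is 7-hydroxy-5-methoxy-8-[(2R)-2-methylbutanoyl]chroman-2-one, with its C7 hydroxyl left free on purpose.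

Key step: step 5

Remark: the C7 hydroxyl of the dihydrocoumarin is kept unprotected by design. As its lithium phenoxide it makes the neighbouring ketone a vinylogous carboxylate, which should resist both enolisation at the stereogenic α-carbon and Baker–Venkataraman-type attack on the lactone, and no deprotection then follows the key step. (R)-2-Methylbutanoic acid is assumed to be available in high enantiomeric purity.

Step 1
Reactants: 1 (R)-2-methylbutanoic acid; 2 phloroglucinol (anhydrous)
Product: 4 (2R)-2-methyl-1-(2,4,6-trihydroxyphenyl)butan-1-one, via (R)-2-methylbutanoyl chloride 3 (not isolated)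
Conditions: (COCl)2 (1.1 equiv), cat. DMF, CH2Cl2, 0 °C → rt, evaporate; then 2, AlCl3 (4 equiv), PhNO2, 0 °C → rt; ice/1 M HCl
Reagents that add atoms: none
Why: Friedel–Crafts acylation of the threefold-symmetric, strongly activated triol through the acylium–AlCl3 complex should stop at the mono-ketone because the first acyl group deactivates the ring, and since no amine base is present and both stages are run cold, neither ketene formation from 3 nor enolisation should erode the (R) centre, which is carried in from 1 and not made here.

Step 2
Reactants: 4 (2R)-2-methyl-1-(2,4,6-trihydroxyphenyl)butan-1-one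
Product: 5 (2R)-1-(2,6-dihydroxy-4-methoxyphenyl)-2-methylbutan-1-one
Conditions: Me2SO4 (1.0 equiv), K2CO3 (1.0 equiv), acetone, rt → 40 °C
Reagents that add atoms: dimethyl sulfate, COS(=O)(=O)OC
Why: Williamson O-methylation should take place at the para hydroxyl because the two ortho hydroxyls are tied up in hydrogen bonds to the ketone while the para hydroxyl is the most acidic and least hindered one, so one equivalent each of K2CO3 and dimethyl sulfate should give the mono-ether, with no stereocentre formed and the phenoxide form keeping the α-carbon from enolising.

Step 3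
Reactants: 5 (2R)-1-(2,6-dihydroxy-4-methoxyphenyl)-2-methylbutan-1-one; 6 Meldrum's acid
Product: 10 7-hydroxy-5-methoxy-8-[(2R)-2-methylbutanoyl]chroman-2-one, via 5-methylene Meldrum's acid 7 (not isolated), via benzyl Meldrum's acid adduct 8 (not isolated), via 2-oxochromane-3-carboxylic acid 9 (not isolated)
Conditions: 6 (1.05 equiv), (CH2O)n (1.0 equiv), pyridine, rt, 1 h; then 5, rt → 90 °C; dilute HCl work-up
Reagents that add atoms: formaldehyde (used as paraformaldehyde), C=O
Why: In this three-component Knoevenagel–Michael–lactonisation–decarboxylation sequence the pre-formed methylene donor 7 is attacked by the phenoxide carbon of 5 at either of its two equivalent free ring positions to give 8, the only hydroxyl ortho to the new CH2 (the one next to the acyl group, since the other neighbour carries OMe) opens the dioxanedione with loss of acetone to give acid 9, and this malonic half ester loses CO2 on warming, so the regiochemistry of the lactone is fixed by the substitution pattern and no stereocentre is formed.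

Step 4
Reactants: 11 propionyl chloride (two molecules are consumed for each molecule of 13)
Product: 13 (Z)-4-ethylidene-3-methyloxetan-2-one (methylketene dimer; racemic), via methylketene 12 (not isolated)
Conditions: 11 (2 equiv per 13), Et3N (1.0 equiv per 11), Et2O, 0 °C → rt; filter, distil under reduced pressure
Reagents that add atoms: propionyl chloride (the second molecule, which enters as a second methylketene 12), CCC(=O)Cl
Why: Dehydrochlorination of each of the two acid chloride molecules by Et3N gives methylketene, and the amine dimerises two such molecules head to tail (ammonium enolate of one acylated by the other, then β-lactone closure) to the (Z)-alkylidene β-lactone that is the usual dimer of aldoketenes, whose single stereocentre may be racemic because it ends as sp2 C5 of the pyrone.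

Step 5
Reactants: 10 7-hydroxy-5-methoxy-8-[(2R)-2-methylbutanoyl]chroman-2-one; 13 (Z)-4-ethylidene-3-methyloxetan-2-one
Product: 16 3-{[2,4-dihydroxy-6-methoxy-3-[(2R)-2-methylbutanoyl]phenyl]methyl}-6-ethyl-4-hydroxy-5-methyl-2H-pyran-2-one (the target), via dilithium phenoxide-enolate 14 (not isolated), via 3-(2-methyl-3-oxopentanoyl) lactone 15 (not isolated)
Conditions: LiN(SiMe3)2 (2.0 equiv), THF, −78 °C (10 added to the base); then 13 (1.05 equiv), −78 °C → rt; 1 M HCl (aq), 0 °C
Reagents that add atoms: none
Why: Proposed new method: two equivalents of LiN(SiMe3)2 convert 10 into dianion 14 (C7 phenoxide first, then the C3 lactone enolate), whose enolate carbon attacks the strained acyl carbon of 13; acyl–oxygen cleavage forms C3–C4 and unveils the C6 enolate oxygen of 15, which, directly or after proton shuffling to the C4/C6 β-diketonate, adds to the lactone carbonyl C2 and expels the arene oxide, and tautomerisation of the resulting pyran-2,4-dione gives the 4-oxido-2-pyrone that the acidic quench protonates. The closest known reaction types are the C-acylation of stabilised carbanions by diketene and alkylketene dimers and the base-induced closure of 3,5-dioxo esters to 4-hydroxy-2-pyrones. The single ring closure is a 6-exo-trig attack of oxygen on C2 by addition–elimination, driven by the aryl oxide leaving group and by formation of the acidic, aromatic pyrone anion. No stereocentre is created (C3 and the dimer-derived C5 end as sp2 carbons), and the (R) centre is a spectator. The step needs enolisation at the lactone CH2 and not at the ketone α-CH, which the C7 phenoxide (vinylogous carboxylate, chelated lithium) and the hindered tertiary C–H should secure, and it needs C-acylation by the enolate in preference to O-acylation of the phenoxide, which the far higher nucleophilicity of the enolate at −78 °C and the use of one equivalent of 13 should secure. Limiting the base to two equivalents keeps the new chain a monoanion, so that closure should go through oxygen (pyrone) and not through the terminal carbon (cyclohexanetrione).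

After step 5 only extraction and crystallisation, or chromatography on silica with an AcOH-doped eluent, remain; no further transformation is needed.

Compound list
1 | (R)-2-methylbutanoic acid | OC(=O)[C@H](C)CC | starting material
2 | phloroglucinol (benzene-1,3,5-triol) | Oc1cc(O)cc(O)c1 | starting material
3 | (R)-2-methylbutanoyl chloride | ClC(=O)[C@H](C)CC | intermediate
4 | (2R)-2-methyl-1-(2,4,6-trihydroxyphenyl)butan-1-one | O=C([C@H](C)CC)c1c(O)cc(O)cc1O | intermediate
5 | (2R)-1-(2,6-dihydroxy-4-methoxyphenyl)-2-methylbutan-1-one | COc1cc(O)c(C(=O)[C@H](C)CC)c(O)c1 | intermediate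
6 | Meldrum's acid (2,2-dimethyl-1,3-dioxane-4,6-dione) | CC1(C)OC(=O)CC(=O)O1 | starting material
7 | 5-methylene Meldrum's acid (2,2-dimethyl-5-methylidene-1,3-dioxane-4,6-dione) | C=C1C(=O)OC(C)(C)OC1=O | intermediate
8 | 5-{[2,4-dihydroxy-6-methoxy-3-[(2R)-2-methylbutanoyl]phenyl]methyl}-2,2-dimethyl-1,3-dioxane-4,6-dione | COc1cc(O)c(C(=O)[C@H](C)CC)c(O)c1CC1C(=O)OC(C)(C)OC1=O | intermediate
9 | 7-hydroxy-5-methoxy-8-[(2R)-2-methylbutanoyl]-2-oxochromane-3-carboxylic acid (both C3 epimers) | OC(=O)C1Cc2c(OC)cc(O)c(C(=O)[C@H](C)CC)c2OC1=O | intermediate
10 | 7-hydroxy-5-methoxy-8-[(2R)-2-methylbutanoyl]chroman-2-one | O=C1CCc2c(OC)cc(O)c(C(=O)[C@H](C)CC)c2O1 | intermediate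
11 | propionyl chloride | CCC(=O)Cl | starting material
12 | methylketene (prop-1-en-1-one) | CC=C=O | intermediate
13 | (Z)-4-ethylidene-3-methyloxetan-2-one (methylketene dimer; racemic) | C/C=C1\OC(=O)C1C | intermediate
14 | dilithium 5-methoxy-8-[(2R)-2-methylbutanoyl]-4H-chromene-2,7-diolate (phenoxide–lactone enolate of 10) | [Li+].[Li+].[O-]C1=CCc2c(OC)cc([O-])c(C(=O)[C@H](C)CC)c2O1 | intermediate
15 | 7-hydroxy-5-methoxy-8-[(2R)-2-methylbutanoyl]-3-(2-methyl-3-oxopentanoyl)chroman-2-one (present as its lithium salt; epimers at C3 and at the side-chain CH) | CCC(=O)C(C)C(=O)C1Cc2c(OC)cc(O)c(C(=O)[C@H](C)CC)c2OC1=O | intermediate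
16 | 3-{[2,4-dihydroxy-6-methoxy-3-[(2R)-2-methylbutanoyl]phenyl]methyl}-6-ethyl-4-hydroxy-5-methyl-2H-pyran-2-one | CCc1oc(=O)c(Cc2c(OC)cc(O)c(C(=O)[C@H](C)CC)c2O)c(O)c1C | target

Total step count: 5
Longest linear sequence: 4 steps (steps 1, 2, 3 and 5); step 4 is a one-step side branch.

Steps most likely to fail

1. Step 5. The enolate may act as a base towards the C3–H of the ketene dimer instead of adding to its carbonyl, the phenoxide may be O-acylated, or the acylated lactone may stall before translactonisation. The fallback uses known chemistry, sets out from compound 5 and comes back at compound 16; the pyrone is made first and then joined through a Mannich/methide alkylation. Commercial methyl 3-oxopentanoate (CCC(=O)CC(=O)OC) would be doubly deprotonated (NaH, then n-BuLi, THF, 0 °C) and acylated at C4 with N-methoxy-N-methylpropanamide to give methyl 4-methyl-3,5-dioxoheptanoate F1. DBU in toluene should close this to 6-ethyl-4-hydroxy-5-methyl-2H-pyran-2-one F2 with loss of methanol. Aminomethylation at C3 with dimethylmethyleneiminium iodide (CH2Cl2, rt) would give 3-[(dimethylamino)methyl]-6-ethyl-4-hydroxy-5-methyl-2H-pyran-2-one F3. On warming with 5 (NaOAc, MeCN, 60 °C) this should lose dimethylamine to 6-ethyl-5-methyl-3-methylidene-2H-pyran-2,4(3H)-dione F4, to which 5 adds through either of its two equivalent free ring carbons to give 16. Symmetrical coupling of two pyrone units is the price of this route and is limited by forming F3 before 5 is added.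

2. Step 3. Arylmethylation of a second molecule of 5 (diarylmethane formation) or a second annulation at C6 of the product may compete with the wanted mono-annulation. The fallback sets out from compound 5 and comes back at compound 9, carrying the one-carbon unit in at the aldehyde oxidation level so that no free formaldehyde is present. Vilsmeier–Haack formylation (POCl3, DMF, MeCN, 0 °C → rt; aqueous NaOAc) at one of the two equivalent ring positions would give 2,4-dihydroxy-6-methoxy-3-[(2R)-2-methylbutanoyl]benzaldehyde F5. Knoevenagel condensation with 6 (EtOH, cat. piperidinium acetate, rt) with spontaneous lactonisation and loss of acetone should give 7-hydroxy-5-methoxy-8-[(2R)-2-methylbutanoyl]-2-oxo-2H-chromene-3-carboxylic acid F6. Hydrogenation of its electron-poor C3=C4 bond (H2, Pd/C, EtOAc, rt) would give 9, which is decarboxylated to 10 by warming in pyridine as in step 3.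

3. Step 1. Partial loss of configuration at the α-carbon through enolisation of the acyl chloride–AlCl3 complex or through ketene formation, and diacylation of the ring, are the likely failures; the enantiomeric purity of 4 should be checked by chiral HPLC before going on. The fallback sets out from compounds 1 and 2 and comes back at compound 4, replacing the Lewis-acid acylation by an aryllithium addition. Acid 1 would be coupled with MeNH(OMe)·HCl (EDC·HCl, iPr2NEt, CH2Cl2) to give (2R)-N-methoxy-N,2-dimethylbutanamide F7. Triol 2 would be converted (MOMCl, iPr2NEt, CH2Cl2) into 1,3,5-tris(methoxymethoxy)benzene F8. Lithiation between two of its ether groups (n-BuLi, THF, 0 °C) would give 2,4,6-tris(methoxymethoxy)phenyllithium F9, which should add to F7 at −78 °C; the chelated tetrahedral adduct collapses only on work-up, giving (2R)-2-methyl-1-[2,4,6-tris(methoxymethoxy)phenyl]butan-1-one F10. Mild acetal cleavage (HCl, MeOH, rt) would then give 4.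

Further compounds
F1 | step 5 | methyl 4-methyl-3,5-dioxoheptanoate | CCC(=O)C(C)C(=O)CC(=O)OC
F2 | step 5 | 6-ethyl-4-hydroxy-5-methyl-2H-pyran-2-one | CCc1oc(=O)cc(O)c1C
F3 | step 5 | 3-[(dimethylamino)methyl]-6-ethyl-4-hydroxy-5-methyl-2H-pyran-2-one | CCc1oc(=O)c(CN(C)C)c(O)c1C
F4 | step 5 | 6-ethyl-5-methyl-3-methylidene-2H-pyran-2,4(3H)-dione | CCC1=C(C)C(=O)C(=C)C(=O)O1
F5 | step 3 | 2,4-dihydroxy-6-methoxy-3-[(2R)-2-methylbutanoyl]benzaldehyde | COc1cc(O)c(C(=O)[C@H](C)CC)c(O)c1C=O
F6 | step 3 | 7-hydroxy-5-methoxy-8-[(2R)-2-methylbutanoyl]-2-oxo-2H-chromene-3-carboxylic acid | OC(=O)C1=Cc2c(OC)cc(O)c(C(=O)[C@H](C)CC)c2OC1=O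
F7 | step 1 | (2R)-N-methoxy-N,2-dimethylbutanamide | CON(C)C(=O)[C@H](C)CC
F8 | step 1 | 1,3,5-tris(methoxymethoxy)benzene | COCOc1cc(OCOC)cc(OCOC)c1
F9 | step 1 | 2,4,6-tris(methoxymethoxy)phenyllithium | [Li]c1c(OCOC)cc(OCOC)cc1OCOC
F10 | step 1 | (2R)-2-methyl-1-[2,4,6-tris(methoxymethoxy)phenyl]butan-1-one | COCOc1cc(OCOC)c(C(=O)[C@H](C)CC)c(OCOC)c1
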